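Both end groups are the same (2R,3R)-2,3-dihydroxy β-ring (ring A free, ring B sulfated at O3′), so one ring building block is used twice. Each ring is assembled by a [3+3] union of 2,2-dimethylpropanedial and crotonaldehyde under one chiral carbene catalyst: a cross-acyloin step joins C2 to C3 and an intramolecular Stetter step joins C6 to C5. The step exploits that ring carbons C3 (oxygen-bearing) and C6 (polyene-bearing) stand 1,4 and can both be carbonyl carbons; its precursor is an acyclic α′-hydroxy enone aldehyde. Directed reduction, enol triflate formation (C5=C6), Stille coupling and two Wittig reactions with the C10 dialdehyde finish the skeleton; O3′ is sulfated at the C15 phosphonium stage.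

Key step: step 2

Remark: ring atoms carry carotenoid numbers (C1 quaternary, C2 and C3 carbinol carbons, C4 methylene, C5 methyl-bearing and C6 chain-bearing alkene carbons; primes mark ring B and its half of the chain), and the Why lines use these numbers.
Remark (assumption): the facial sense of the triazolium catalyst in step 2 cannot be predicted safely; the enantiomer named is assumed to give the (R)-carbinol, and its antipode would be used if a test run shows the opposite.
Remark (assumption): the target is drawn as the free hydrogen sulfate, so 20 is written in that neutral form; 18 is written as the phosphonium sulfate inner salt and 19 as its sodium salt, and the final product would be handled as the sodium salt and acidified only at the end.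

Step 1
Reactants: 1 2,2-dimethylpropane-1,3-diol (neopentyl glycol)
Product: 2 2,2-dimethylpropanedial
Conditions: (COCl)2, DMSO, CH2Cl2, −78 °C; then Et3N, −78 °C to rt; used as a dried solution
Reagents that add atoms: none
Why: Swern oxidation takes both primary alcohols to the aldehyde level without over-oxidation, and the product has no α-hydrogen, so it cannot enolise or self-condense.

Step 2
Reactants: 2 2,2-dimethylpropanedial; 3 (E)-but-2-enal (crotonaldehyde)
Product: 5 (3R)-3-hydroxy-2,2,6-trimethylcyclohexane-1,4-dione (both C6 epimers), via acyloin enone 4 (not isolated)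
Conditions: 2 (1.5 equiv), (5aS,10bR)-2-(pentafluorophenyl)-5a,10b-dihydro-4H,6H-indeno[2,1-b][1,2,4]triazolo[4,3-d][1,4]oxazin-2-ium tetrafluoroborate (15 mol%), i-Pr2NEt (15 mol%), toluene, 0 °C to rt, 3 added slowly
Reagents that add atoms: none
Why: Proposed new method: the triazolylidene adds to 3 and the resulting Breslow intermediate, reacting as an acyl anion, attacks one aldehyde of 2 to give acyloin 4 (C2–C3 bond), after which the carbene adds to the remaining aldehyde of 4 and that Breslow intermediate adds to the β-carbon of the enone (C5–C6 bond) before proton transfer releases the catalyst and the 1,4-dione. The closest known reaction types are the carbene-catalysed cross-acyloin (benzoin) reaction, the Stetter reaction with enals as acyl donors and the asymmetric intramolecular Stetter reaction; their union in one [3+3] annulation is the new element. The single ring closes by a 6-endo-trig conjugate addition with the enone carbonyl C3 inside the new ring. The carbinol centre C2 is set by the chiral catalyst in the acyloin step (face selection on the aldehyde of 2), whereas the methyl-bearing centre C5 may form as a mixture because step 5 erases it. The step needs acyl-anion instead of homoenolate reactivity of 3 and cross- instead of homo-coupling: the electron-poor N-pentafluorophenyl catalyst with a weak amine base in an aprotic solvent favours the former, 2 cannot enolise and is the most electrophilic aldehyde present, and all acyloin equilibria are reversible while only the Stetter closure is irreversible, so it should drain the mixture toward 5.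

Step 3
Reactants: 5 (3R)-3-hydroxy-2,2,6-trimethylcyclohexane-1,4-dione
Product: 6 (3R,4R)-3,4-dihydroxy-2,2,6-trimethylcyclohexan-1-one (both C6 epimers)
Conditions: Me4NBH(OAc)3, MeCN–AcOH, −30 °C
Reagents that add atoms: none
Why: Hydroxyl-directed triacetoxyborohydride reduction (Evans–Saksena type) delivers hydride from the boron bound to O2 to the neighbouring C3 ketone on the face of O2, so the new hydroxyl at C3 should stand trans to O2 (R at C3), while the C6 ketone, hindered by C1 and C5 and reachable only through a bridged transition state, should remain.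

Step 4
Reactants: 6 (3R,4R)-3,4-dihydroxy-2,2,6-trimethylcyclohexan-1-one
Product: 7 (3R,4R)-2,2,6-trimethyl-3,4-bis(triethylsilyloxy)cyclohexan-1-one (both C6 epimers)
Conditions: Et3SiCl, imidazole, 4-(dimethylamino)pyridine (cat.), DMF, 40 °C
Reagents that add atoms: chlorotriethylsilane, CC[Si](Cl)(CC)CC
Why: Silyl ether formation protects both hydroxyls against the strong base of step 5; the nucleophilic catalyst and gentle warming should overcome the neopentyl hindrance at O2, and no stereocentre is touched.

Step 5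
Reactants: 7 (3R,4R)-2,2,6-trimethyl-3,4-bis(triethylsilyloxy)cyclohexan-1-one
Product: 9 (4R,5R)-2,6,6-trimethyl-4,5-bis(triethylsilyloxy)cyclohex-1-en-1-yl trifluoromethanesulfonate, via potassium enolate 8 (not isolated)
Conditions: KN(SiMe3)2, THF, −78 °C; then PhNTf2, −78 °C to 0 °C
Reagents that add atoms: N-phenylbis(trifluoromethanesulfonimide), O=S(=O)(N(c1ccccc1)S(=O)(=O)C(F)(F)F)C(F)(F)F
Why: Enolisation can occur only toward C5 because C1 is quaternary, and O-triflation of the enolate (enol triflate formation) creates the ring double bond C5=C6 and removes the uncontrolled C5 centre.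

Step 6
Reactants: 10 (E)-3-methylpent-2-en-4-yn-1-ol
Product: 11 (2E,4E)-3-methyl-5-(tributylstannyl)penta-2,4-dien-1-ol
Conditions: Bu3SnH, PdCl2(PPh3)2 (2 mol%), THF, 0 °C to rt
Reagents that add atoms: tributyltin hydride, CCCC[SnH](CCCC)CCCC
Why: Palladium-catalysed hydrostannation adds Sn–H syn across the terminal alkyne with tin at the terminal carbon, which gives the (4E)-alkenylstannane and leaves the (2E) double bond unchanged.

Step 7
Reactants: 9 (4R,5R)-2,6,6-trimethyl-4,5-bis(triethylsilyloxy)cyclohex-1-en-1-yl trifluoromethanesulfonate; 11 (2E,4E)-3-methyl-5-(tributylstannyl)penta-2,4-dien-1-ol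
Product: 12 (2E,4E)-3-methyl-5-[(4R,5R)-2,6,6-trimethyl-4,5-bis(triethylsilyloxy)cyclohex-1-en-1-yl]penta-2,4-dien-1-ol
Conditions: Pd2(dba)3 (tris(dibenzylideneacetone)dipalladium, 2.5 mol%), AsPh3 (20 mol%), NMP, 60 °C
Reagents that add atoms: none
Why: Stille cross-coupling joins C6 to C7 with retention of both alkene geometries; the weakly bound arsine ligand in a polar solvent should speed transmetalation, the slow event for enol triflates with two ortho substituents.

Step 8
Reactants: 12 (2E,4E)-3-methyl-5-[(4R,5R)-2,6,6-trimethyl-4,5-bis(triethylsilyloxy)cyclohex-1-en-1-yl]penta-2,4-dien-1-ol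
Product: 14 [(2E,4E)-5-[(4R,5R)-4,5-dihydroxy-2,6,6-trimethylcyclohex-1-en-1-yl]-3-methylpenta-2,4-dien-1-yl]triphenylphosphonium bromide, via desilylated triol 13 (not isolated)
Conditions: PPh3·HBr, MeOH, rt
Reagents that add atoms: triphenylphosphine hydrobromide, Br.c1ccc(cc1)P(c1ccccc1)c1ccccc1
Why: The acid methanolyses both triethylsilyl ethers, and the dienylic alcohol then ionises so that PPh3 captures the pentadienyl cation at its terminal carbon (phosphonium salt formation, E,E under thermodynamic control), while the homoallylic and neopentyl secondary hydroxyls should not ionise.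

Step 9
Reactants: 14 [(2E,4E)-5-[(4R,5R)-4,5-dihydroxy-2,6,6-trimethylcyclohex-1-en-1-yl]-3-methylpenta-2,4-dien-1-yl]triphenylphosphonium bromide; 15 (2E,4E,6E)-2,7-dimethylocta-2,4,6-trienedial
Product: 17 (2E,4E,6E,8E,10E,12E)-13-[(4R,5R)-4,5-dihydroxy-2,6,6-trimethylcyclohex-1-en-1-yl]-2,7,11-trimethyltrideca-2,4,6,8,10,12-hexaenal, via ylide 16 (not isolated)
Conditions: 15 (3 equiv), NaOMe, MeOH–CH2Cl2, 0 °C to rt; then EtOAc, 70 °C
Reagents that add atoms: none
Why: Wittig olefination with an excess of the symmetrical dialdehyde should stop at the mono-adduct, and the new C11=C12 bond, formed as an E/Z mixture, should equilibrate thermally to the E isomer as is usual for polyenes.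

Step 10
Reactants: 14 [(2E,4E)-5-[(4R,5R)-4,5-dihydroxy-2,6,6-trimethylcyclohex-1-en-1-yl]-3-methylpenta-2,4-dien-1-yl]triphenylphosphonium bromide
Product: 18 [(2E,4E)-5-[(4R,5R)-5-hydroxy-2,6,6-trimethyl-4-(sulfonatooxy)cyclohex-1-en-1-yl]-3-methylpenta-2,4-dien-1-yl]triphenylphosphonium (inner salt)
Conditions: SO3·pyridine (1.1 equiv), pyridine, 0 °C
Reagents that add atoms: sulfur trioxide pyridine complex, O=S(=O)([O-])[n+]1ccccc1
Why: O-Sulfation with the SO3–amine complex should select the C3′ hydroxyl, because the C2′ hydroxyl is neopentyl (next to the quaternary C1′) and flanked on both sides, while the weakly basic medium leaves the phosphonium group untouched and the product separates as the inner salt.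

Step 11
Reactants: 18 [(2E,4E)-5-[(4R,5R)-5-hydroxy-2,6,6-trimethyl-4-(sulfonatooxy)cyclohex-1-en-1-yl]-3-methylpenta-2,4-dien-1-yl]triphenylphosphonium (inner salt); 17 (2E,4E,6E,8E,10E,12E)-13-[(4R,5R)-4,5-dihydroxy-2,6,6-trimethylcyclohex-1-en-1-yl]-2,7,11-trimethyltrideca-2,4,6,8,10,12-hexaenal
Product: 20 (all-E)-(2R,3R,2′R,3′R)-β,β-carotene-2,3,2′,3′-tetrol 3′-(hydrogen sulfate), the target, via sulfated ylide 19 (not isolated)
Conditions: 18 (1.3 equiv), NaOMe (1.2 equiv relative to 18), MeOH–CH2Cl2, 0 °C to rt; then EtOH, 70 °C; then cold 0.1 M aq HCl, rapid extraction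
Reagents that add atoms: none
Why: The second Wittig olefination forms C11′=C12′ and completes the C40 chain, the sulfate monoester anion being inert to methoxide under these conditions and the stereocentres remote, and thermal equilibration should give the all-E polyene before brief cold acidification frees the hydrogen sulfate.

Compound list
1 | 2,2-dimethylpropane-1,3-diol (neopentyl glycol) | OCC(C)(C)CO | starting material
2 | 2,2-dimethylpropanedial | O=CC(C)(C)C=O | intermediate
3 | (E)-but-2-enal (crotonaldehyde) | C/C=C/C=O | starting material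
4 | (3R,5E)-3-hydroxy-2,2-dimethyl-4-oxohept-5-enal | O=CC(C)(C)[C@@H](O)C(=O)/C=C/C | intermediate
5 | (3R)-3-hydroxy-2,2,6-trimethylcyclohexane-1,4-dione (both C6 epimers) | O=C1C(C)(C)[C@@H](O)C(=O)CC1C | intermediate
6 | (3R,4R)-3,4-dihydroxy-2,2,6-trimethylcyclohexan-1-one (both C6 epimers) | O=C1C(C)(C)[C@@H](O)[C@H](O)CC1C | intermediate
7 | (3R,4R)-2,2,6-trimethyl-3,4-bis(triethylsilyloxy)cyclohexan-1-one (both C6 epimers) | O=C1C(C)(C)[C@@H](O[Si](CC)(CC)CC)[C@H](O[Si](CC)(CC)CC)CC1C | intermediate
8 | potassium (4R,5R)-2,6,6-trimethyl-4,5-bis(triethylsilyloxy)cyclohex-1-en-1-olate | CC1=C([O-])C(C)(C)[C@@H](O[Si](CC)(CC)CC)[C@H](O[Si](CC)(CC)CC)C1.[K+] | intermediate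
9 | (4R,5R)-2,6,6-trimethyl-4,5-bis(triethylsilyloxy)cyclohex-1-en-1-yl trifluoromethanesulfonate | CC1=C(OS(=O)(=O)C(F)(F)F)C(C)(C)[C@@H](O[Si](CC)(CC)CC)[C@H](O[Si](CC)(CC)CC)C1 | intermediate
10 | (E)-3-methylpent-2-en-4-yn-1-ol | C#C/C(C)=C/CO | starting material
11 | (2E,4E)-3-methyl-5-(tributylstannyl)penta-2,4-dien-1-ol | CCCC[Sn](CCCC)(CCCC)/C=C/C(C)=C/CO | intermediate
12 | (2E,4E)-3-methyl-5-[(4R,5R)-2,6,6-trimethyl-4,5-bis(triethylsilyloxy)cyclohex-1-en-1-yl]penta-2,4-dien-1-ol | CC1=C(/C=C/C(C)=C/CO)C(C)(C)[C@@H](O[Si](CC)(CC)CC)[C@H](O[Si](CC)(CC)CC)C1 | intermediate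
13 | (2E,4E)-5-[(4R,5R)-4,5-dihydroxy-2,6,6-trimethylcyclohex-1-en-1-yl]-3-methylpenta-2,4-dien-1-ol | CC1=C(/C=C/C(C)=C/CO)C(C)(C)[C@@H](O)[C@H](O)C1 | intermediate
14 | [(2E,4E)-5-[(4R,5R)-4,5-dihydroxy-2,6,6-trimethylcyclohex-1-en-1-yl]-3-methylpenta-2,4-dien-1-yl]triphenylphosphonium bromide | CC1=C(/C=C/C(C)=C/C[P+](c2ccccc2)(c2ccccc2)c2ccccc2)C(C)(C)[C@@H](O)[C@H](O)C1.[Br-] | intermediate
15 | (2E,4E,6E)-2,7-dimethylocta-2,4,6-trienedial | O=C/C(C)=C/C=C/C=C(C)/C=O | starting material
16 | [(2E,4E)-5-[(4R,5R)-4,5-dihydroxy-2,6,6-trimethylcyclohex-1-en-1-yl]-3-methylpenta-2,4-dien-1-ylidene]triphenylphosphorane | CC1=C(/C=C/C(C)=C/C=P(c2ccccc2)(c2ccccc2)c2ccccc2)C(C)(C)[C@@H](O)[C@H](O)C1 | intermediate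
17 | (2E,4E,6E,8E,10E,12E)-13-[(4R,5R)-4,5-dihydroxy-2,6,6-trimethylcyclohex-1-en-1-yl]-2,7,11-trimethyltrideca-2,4,6,8,10,12-hexaenal | O=C/C(C)=C/C=C/C=C(C)/C=C/C=C(C)/C=C/C1=C(C)C[C@@H](O)[C@H](O)C1(C)C | intermediate
18 | [(2E,4E)-5-[(4R,5R)-5-hydroxy-2,6,6-trimethyl-4-(sulfonatooxy)cyclohex-1-en-1-yl]-3-methylpenta-2,4-dien-1-yl]triphenylphosphonium (inner salt) | CC1=C(/C=C/C(C)=C/C[P+](c2ccccc2)(c2ccccc2)c2ccccc2)C(C)(C)[C@@H](O)[C@H](OS(=O)(=O)[O-])C1 | intermediate
19 | sodium (1R,6R)-6-hydroxy-3,5,5-trimethyl-4-[(1E,3E)-3-methyl-5-(triphenyl-λ5-phosphanylidene)penta-1,3-dien-1-yl]cyclohex-3-en-1-yl sulfate | CC1=C(/C=C/C(C)=C/C=P(c2ccccc2)(c2ccccc2)c2ccccc2)C(C)(C)[C@@H](O)[C@H](OS(=O)(=O)[O-])C1.[Na+] | intermediate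
20 | (all-E)-(2R,3R,2′R,3′R)-β,β-carotene-2,3,2′,3′-tetrol 3′-(hydrogen sulfate) | CC1=C(/C=C/C(C)=C/C=C/C(C)=C/C=C/C=C(C)/C=C/C=C(C)/C=C/C2=C(C)C[C@@H](OS(=O)(=O)O)[C@H](O)C2(C)C)C(C)(C)[C@@H](O)[C@H](O)C1 | target

Total step count: 11. Longest linear sequence: 9 steps (steps 1 to 5, 7 and 8, then step 9 or step 10, then step 11; step 6 is a one-step side branch, and steps 9 and 10 are parallel branches from 14).

Steps most likely to fail

1. Step 2 (the new method). Crotonaldehyde may be diverted into homoenolate or homo-acyloin channels. The 6-endo Stetter closure may be too slow to drain the reversible acyloins. Facial control at C2 may be weak. The fallback uses known chemistry, sets out from 2 and 3 and comes back to the route at 5. Crotonaldehyde 3 is converted with HBr and propane-1,3-diol into 2-(2-bromopropyl)-1,3-dioxane F1. Its Grignard reagent (Mg, THF) is added at −78 °C to an excess of 2 to give 5-(1,3-dioxan-2-yl)-3-hydroxy-2,2,4-trimethylpentanal F2. Dess–Martin oxidation gives 5-(1,3-dioxan-2-yl)-2,2,4-trimethyl-3-oxopentanal F3, and aqueous acid frees 2,2,4-trimethyl-3-oxohexanedial F4. An azolium-catalysed intramolecular acyloin condensation of this 1,6-dialdehyde (the chiral triazolium salt, as whichever antipode gives (3R)-5 from F4; i-Pr2NEt), in which only the unhindered aldehyde can become the acyl donor, should close the ring to 5.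

2. Step 10. Site selection between the two secondary hydroxyls may be poor, or sulfation may occur twice. The fallback sets out from 14 and comes back at 18. Heating 14 with Bu2SnO in MeOH and evaporation gives the dibutylstannylene acetal of 14 F5. SO3·NMe3 in DMF at rt should then react at the tin-activated, less hindered O3′, and aqueous work-up gives 18.

3. Step 7. Transmetalation at the enol triflate with two ortho substituents may be slow, so that protodestannylation and homocoupling of 11 or reduction of the triflate take over. The fallback sets out from 7 and 10 and comes back at 12. The dilithio derivative of 10 (n-BuLi, 2 equiv, THF, CeCl3) is added to ketone 7 to give (3R,4R)-1-[(3E)-5-hydroxy-3-methylpent-3-en-1-yn-1-yl]-2,2,6-trimethyl-3,4-bis(triethylsilyloxy)cyclohexan-1-ol F6. Ac2O–pyridine acetylates only the primary hydroxyl to give (2E)-5-[(3R,4R)-1-hydroxy-2,2,6-trimethyl-3,4-bis(triethylsilyloxy)cyclohexyl]-3-methylpent-2-en-4-yn-1-yl acetate F7. POCl3–pyridine dehydrates the tertiary alcohol toward C5, the only position with a β-hydrogen, to give (2E)-3-methyl-5-[(4R,5R)-2,6,6-trimethyl-4,5-bis(triethylsilyloxy)cyclohex-1-en-1-yl]pent-2-en-4-yn-1-yl acetate F8. LiAlH4 in THF removes the acetate and reduces the triple bond of the pent-2-en-4-yn-1-ol unit trans, which should give 12.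

Further compounds
F1 | step 2 | 2-(2-bromopropyl)-1,3-dioxane | CC(Br)CC1OCCCO1
F2 | step 2 | 5-(1,3-dioxan-2-yl)-3-hydroxy-2,2,4-trimethylpentanal | O=CC(C)(C)C(O)C(C)CC1OCCCO1
F3 | step 2 | 5-(1,3-dioxan-2-yl)-2,2,4-trimethyl-3-oxopentanal | O=CC(C)(C)C(=O)C(C)CC1OCCCO1
F4 | step 2 | 2,2,4-trimethyl-3-oxohexanedial | O=CC(C)(C)C(=O)C(C)CC=O
F5 | step 10 | dibutylstannylene acetal of 14 (2,2-dibutyl-1,3,2-dioxastannolane across O2′ and O3′, phosphonium bromide) | CC1=C(/C=C/C(C)=C/C[P+](c2ccccc2)(c2ccccc2)c2ccccc2)C(C)(C)[C@H]3O[Sn](CCCC)(CCCC)O[C@@H]3C1.[Br-]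
F6 | step 7 | (3R,4R)-1-[(3E)-5-hydroxy-3-methylpent-3-en-1-yn-1-yl]-2,2,6-trimethyl-3,4-bis(triethylsilyloxy)cyclohexan-1-ol | OC1(C#C/C(C)=C/CO)C(C)(C)[C@@H](O[Si](CC)(CC)CC)[C@H](O[Si](CC)(CC)CC)CC1C
F7 | step 7 | (2E)-5-[(3R,4R)-1-hydroxy-2,2,6-trimethyl-3,4-bis(triethylsilyloxy)cyclohexyl]-3-methylpent-2-en-4-yn-1-yl acetate | OC1(C#C/C(C)=C/COC(C)=O)C(C)(C)[C@@H](O[Si](CC)(CC)CC)[C@H](O[Si](CC)(CC)CC)CC1C
F8 | step 7 | (2E)-3-methyl-5-[(4R,5R)-2,6,6-trimethyl-4,5-bis(triethylsilyloxy)cyclohex-1-en-1-yl]pent-2-en-4-yn-1-yl acetate | CC1=C(C#C/C(C)=C/COC(C)=O)C(C)(C)[C@@H](O[Si](CC)(CC)CC)[C@H](O[Si](CC)(CC)CC)C1
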